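**Retrosynthetic overview**

1. Target 18 ⇒ aromatic acylphloroglucinol 14 by a late, ligand-controlled Pd dearomative C-prenylation (ring quaternary centre). Ring order: benzene ring bought, cyclopentane built in step 4, cyclohexadienone revealed last.
2. 14 ⇒ trans-2,3-disubstituted cyclopentanone 12 (methyl addition anti to the arylmethyl arm sets C1) ⇒ enone 10 (Cu-catalysed asymmetric conjugate isopropenylation sets C3; C2 follows by equilibration).
3. Key disconnection: enone 10 ⇒ aryl-propyne cobalt complex 8 + ethylene + CO (Pauson–Khand [2+2+1]); bonds C3–C4, C5–C1 and C1–C2 of the five-membered ring form in one operation.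
4. Enabling feature: in the cyclopentanol ring (C1 carbinol, C2 carrying the CH2–aryl link, C3 carrying isopropenyl) C4 and C5 are an unsubstituted CH2–CH2 pair between C3 and the oxygenated C1. The ring is therefore a disguised 2-substituted cyclopent-2-enone: C4–C5 = ethylene, C1 = CO, C2/C3 = a terminal alkyne.
5. 8 ⇒ Nicholas propargylation of acylphloroglucinol 3 (from 2-methylphloroglucinol 1 and isobutyryl chloride 2) with the Co2(CO)6 complex of propargyl alcohol, then silylation.

Key step: step 4

Remark: the target is drawn as one enol tautomer of a β-triketone; the tautomers interconvert freely and share all four stereocentres, so the route aims at this constitution and configuration whatever enol form is isolated.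

**Route**

Step 1
Reactants: 1 2-methylbenzene-1,3,5-triol (2-methylphloroglucinol); 2 2-methylpropanoyl chloride
Product: 3 2-methyl-1-(2,4,6-trihydroxy-3-methylphenyl)propan-1-one
Conditions: AlCl3 (4 equiv), PhNO2, rt → 65 °C; then ice/aq HCl
Reagents that add atoms: none
Why: Friedel–Crafts C-acylation at one of the two equivalent free ring positions of the phloroglucinol, the first acyl group deactivating the ring against a second acylation and any aryl ester rearranging to the ketone under the conditions (Fries).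

Step 2
Reactants: 3 2-methyl-1-(2,4,6-trihydroxy-3-methylphenyl)propan-1-one; 4 prop-2-yn-1-ol; 5 Co2(CO)8
Product: 7 Co2(CO)6 complex of 2-methyl-1-[2,4,6-trihydroxy-3-methyl-5-(prop-2-yn-1-yl)phenyl]propan-1-one, via Co2(CO)6 complex of prop-2-yn-1-ol 6 (not isolated)
Conditions: 4, Co2(CO)8, CH2Cl2, rt; then 3, HBF4·OEt2 (30 mol %), CH2Cl2/Et2O, –20 → 0 °C
Reagents that add atoms: none
Why: Nicholas reaction, in which the cobalt-stabilised propargylic cation alkylates the only free and strongly activated ring carbon, O-alkylation being reversible under acid and the cluster both protecting the alkyne from the ortho phenols and being the complex needed in step 4.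

Step 3
Reactants: 7 Co2(CO)6 complex of 2-methyl-1-[2,4,6-trihydroxy-3-methyl-5-(prop-2-yn-1-yl)phenyl]propan-1-one
Product: 8 Co2(CO)6 complex of 2-methyl-1-[2,4,6-tris(tert-butyldimethylsilyloxy)-3-methyl-5-(prop-2-yn-1-yl)phenyl]propan-1-one
Conditions: TBSOTf (4 equiv), 2,6-lutidine (6 equiv), CH2Cl2, 0 °C → rt
Reagents that add atoms: tert-butyldimethylsilyl trifluoromethanesulfonate CC(C)(C)[Si](C)(C)OS(=O)(=O)C(F)(F)F
Why: Silylation of the three phenols with a silyl triflate, which the alkyne cluster tolerates and which is required because free ortho phenols would add to the enone made in step 4 and quench the organometallic reagents of steps 5 and 6.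

Step 4
Reactants: 8 Co2(CO)6 complex of 2-methyl-1-[2,4,6-tris(tert-butyldimethylsilyloxy)-3-methyl-5-(prop-2-yn-1-yl)phenyl]propan-1-one; 9 ethene
Product: 10 2-{[2,4,6-tris(tert-butyldimethylsilyloxy)-3-methyl-5-(2-methylpropanoyl)phenyl]methyl}cyclopent-2-en-1-one
Conditions: ethene (25 bar), Me3NO (7 equiv), 4 Å MS, toluene, 0 → 40 °C, autoclave
Reagents that add atoms: none
Why: Intermolecular Pauson–Khand [2+2+1] cycloaddition of an alkyne–Co2(CO)6 complex with ethylene, the closest precedent being the amine N-oxide-promoted reaction of terminal alkyne complexes with ethylene under moderate pressure to give 2-substituted cyclopent-2-enones. Me3NO oxidises one CO ligand to CO2, ethylene takes the vacant site and inserts into the cobalt–carbon bond of the unsubstituted alkyne terminus (bond C3–C4), CO then inserts into the cobalt–alkyl bond (bond C5–C1) and reductive elimination joins the acyl carbon to the substituted alkyne carbon (bond C1–C2). The five-membered ring is thus closed as a cobaltacycle-mediated three-component cycloaddition whose last event is that reductive elimination, so three C–C bonds and the whole arylmethyl-cyclopentane skeleton come from an aryl-propyne, a C2 gas and a carbonyl ligand. No stereocentre is formed, by design: the flat enone carries exactly the β-carbon C3, the epimerisable C2 and the carbonyl C1 from which the three ring stereocentres are set in the next two steps. The step needs regiocontrol (substituent α to the carbonyl), secured by the terminal alkyne whose bulky arylmethyl group directs ethylene insertion to the CH terminus, and chemoselectivity, secured by running it before any other alkene (isopropenyl, prenyl) is present and by the silyl ethers, which stop the ortho phenols from adding to the new enone.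

Step 5
Reactants: 10 2-{[2,4,6-tris(tert-butyldimethylsilyloxy)-3-methyl-5-(2-methylpropanoyl)phenyl]methyl}cyclopent-2-en-1-one
Product: 12 (2S,3R)-2-{[2,4,6-tris(tert-butyldimethylsilyloxy)-3-methyl-5-(2-methylpropanoyl)phenyl]methyl}-3-(prop-1-en-2-yl)cyclopentan-1-one, via bromomagnesium enolate 11 (not isolated)
Conditions: CH2=C(CH3)MgBr (1.5 equiv), Cu(OTf)2 (5 mol %), 1-[(2S)-1-hydroxy-4-methylpentan-2-yl]-3-(2,4,6-trimethylphenyl)-4,5-dihydroimidazol-3-ium hexafluorophosphate (6 mol %, or its enantiomer), Et2O, –30 °C; aq NH4Cl; then DBU (0.2 equiv), CH2Cl2, rt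
Reagents that add atoms: isopropenylmagnesium bromide C=C(C)[Mg]Br
Why: Copper-catalysed enantioselective conjugate addition of a Grignard reagent to an α-substituted cyclic enone, in which the chiral carbene–copper complex selects the face of C3 (catalyst control, the ligand enantiomer that gives 3R to be fixed on 2-benzylcyclopent-2-en-1-one as a model) and the epimerisable C2 settles trans to the isopropenyl group under DBU (thermodynamic control).

Step 6
Reactants: 12 (2S,3R)-2-{[2,4,6-tris(tert-butyldimethylsilyloxy)-3-methyl-5-(2-methylpropanoyl)phenyl]methyl}-3-(prop-1-en-2-yl)cyclopentan-1-one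
Product: 13 (1R,2S,3R)-1-methyl-2-{[2,4,6-tris(tert-butyldimethylsilyloxy)-3-methyl-5-(2-methylpropanoyl)phenyl]methyl}-3-(prop-1-en-2-yl)cyclopentan-1-ol
Conditions: CeCl3 (anhydrous, 2 equiv), MeMgBr (2 equiv), THF, –78 °C; aq NH4Cl
Reagents that add atoms: methylmagnesium bromide C[Mg]Br
Why: Organocerium 1,2-addition, which is non-basic (C2 is not epimerised) and leaves the aryl ketone shielded by two ortho silyloxy groups untouched, should occur on the ketone face anti to the adjacent bulky C2 arylmethyl arm, placing methyl trans and hydroxyl cis to that arm (1R).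

Step 7
Reactants: 13 (1R,2S,3R)-1-methyl-2-{[2,4,6-tris(tert-butyldimethylsilyloxy)-3-methyl-5-(2-methylpropanoyl)phenyl]methyl}-3-(prop-1-en-2-yl)cyclopentan-1-ol
Product: 14 1-[2,4,6-trihydroxy-3-{[(1S,2R,5R)-2-hydroxy-2-methyl-5-(prop-1-en-2-yl)cyclopentyl]methyl}-5-methylphenyl]-2-methylpropan-1-one
Conditions: TBAF (3.5 equiv), AcOH (3.5 equiv), THF (degassed), 0 °C
Reagents that add atoms: none
Why: Fluoride cleaves the three aryl silyl ethers under buffered, non-acidic conditions, so the tertiary alcohol cannot ionise towards the neighbouring phenol or the isopropenyl group and the electron-rich triphenol is not left as an oxidisable phenoxide.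

Step 8
Reactants: 15 3-methylbut-2-en-1-ol; 16 methyl chloroformate
Product: 17 methyl 3-methylbut-2-en-1-yl carbonate
Conditions: pyridine (1.5 equiv), CH2Cl2, 0 °C
Reagents that add atoms: none
Why: Plain O-acylation of a primary allylic alcohol with a chloroformate under mild base gives the allylic carbonate used as the prenyl donor.

Step 9
Reactants: 14 1-[2,4,6-trihydroxy-3-{[(1S,2R,5R)-2-hydroxy-2-methyl-5-(prop-1-en-2-yl)cyclopentyl]methyl}-5-methylphenyl]-2-methylpropan-1-one; 17 methyl 3-methylbut-2-en-1-yl carbonate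
Product: 18 (6R)-3,5-dihydroxy-4-{[(1S,2R,5R)-2-hydroxy-2-methyl-5-(prop-1-en-2-yl)cyclopentyl]methyl}-6-methyl-6-(3-methylbut-2-en-1-yl)-2-(2-methylpropanoyl)cyclohexa-2,4-dien-1-one
Conditions: Pd2(dba)3·CHCl3 (2.5 mol %), N,N'-(trans-cyclohexane-1,2-diyl)bis[2-(diphenylphosphanyl)benzamide] (7.5 mol %, the enantiomer that delivers the (6R)-dienone), 17 (1.05 equiv), THF (degassed), 0 °C → rt
Reagents that add atoms: none
Why: Tsuji–Trost-type asymmetric allylic dearomatisation, in which zerovalent palladium ionises the carbonate (the methoxide released deprotonates the acylphloroglucinol), the phenoxide attacks the unsubstituted allyl terminus through the methyl-bearing ring carbon (less hindered than the carbon carrying the branched cyclopentylmethyl arm, O-allylation being reversible), and the chiral ligand pocket, not the remote cyclopentane, decides which face of that carbon is alkylated (catalyst control, ligand enantiomer to be fixed in the first trial).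

**Compound list**

1 | 2-methylbenzene-1,3,5-triol | Cc1c(O)cc(O)cc1O | starting material
2 | 2-methylpropanoyl chloride | CC(C)C(Cl)=O | starting material
3 | 2-methyl-1-(2,4,6-trihydroxy-3-methylphenyl)propan-1-one | CC(C)C(=O)c1c(O)cc(O)c(C)c1O | intermediate
4 | prop-2-yn-1-ol | C#CCO | starting material
5 | Co2(CO)8 (dicobalt octacarbonyl) | O=C=[Co](=C=O)(=C=O)(=C=O)[Co](=C=O)(=C=O)(=C=O)=C=O | starting material
6 | Co2(CO)6 complex of prop-2-yn-1-ol | OCC12C3[Co]1(=C=O)(=C=O)(=C=O)[Co]23(=C=O)(=C=O)=C=O | intermediate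
7 | Co2(CO)6 complex of 2-methyl-1-[2,4,6-trihydroxy-3-methyl-5-(prop-2-yn-1-yl)phenyl]propan-1-one | CC(C)C(=O)c1c(O)c(C)c(O)c(CC23C4[Co]2(=C=O)(=C=O)(=C=O)[Co]34(=C=O)(=C=O)=C=O)c1O | intermediate
8 | Co2(CO)6 complex of 2-methyl-1-[2,4,6-tris(tert-butyldimethylsilyloxy)-3-methyl-5-(prop-2-yn-1-yl)phenyl]propan-1-one | CC(C)C(=O)c1c(O[Si](C)(C)C(C)(C)C)c(C)c(O[Si](C)(C)C(C)(C)C)c(CC23C4[Co]2(=C=O)(=C=O)(=C=O)[Co]34(=C=O)(=C=O)=C=O)c1O[Si](C)(C)C(C)(C)C | intermediate
9 | ethene | C=C | starting material
10 | 2-{[2,4,6-tris(tert-butyldimethylsilyloxy)-3-methyl-5-(2-methylpropanoyl)phenyl]methyl}cyclopent-2-en-1-one | CC(C)C(=O)c1c(O[Si](C)(C)C(C)(C)C)c(C)c(O[Si](C)(C)C(C)(C)C)c(CC2=CCCC2=O)c1O[Si](C)(C)C(C)(C)C | intermediate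
11 | bromomagnesium enolate of 12 (isopropenyl-bearing carbon configured as in 12) | C=C(C)[C@@H]1CCC(O[Mg]Br)=C1Cc1c(O[Si](C)(C)C(C)(C)C)c(C)c(O[Si](C)(C)C(C)(C)C)c(C(=O)C(C)C)c1O[Si](C)(C)C(C)(C)C | intermediate
12 | (2S,3R)-2-{[2,4,6-tris(tert-butyldimethylsilyloxy)-3-methyl-5-(2-methylpropanoyl)phenyl]methyl}-3-(prop-1-en-2-yl)cyclopentan-1-one | C=C(C)[C@@H]1CCC(=O)[C@H]1Cc1c(O[Si](C)(C)C(C)(C)C)c(C)c(O[Si](C)(C)C(C)(C)C)c(C(=O)C(C)C)c1O[Si](C)(C)C(C)(C)C | intermediate
13 | (1R,2S,3R)-1-methyl-2-{[2,4,6-tris(tert-butyldimethylsilyloxy)-3-methyl-5-(2-methylpropanoyl)phenyl]methyl}-3-(prop-1-en-2-yl)cyclopentan-1-ol | C=C(C)[C@@H]1CC[C@@](C)(O)[C@H]1Cc1c(O[Si](C)(C)C(C)(C)C)c(C)c(O[Si](C)(C)C(C)(C)C)c(C(=O)C(C)C)c1O[Si](C)(C)C(C)(C)C | intermediate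
14 | 1-[2,4,6-trihydroxy-3-{[(1S,2R,5R)-2-hydroxy-2-methyl-5-(prop-1-en-2-yl)cyclopentyl]methyl}-5-methylphenyl]-2-methylpropan-1-one | C=C(C)[C@@H]1CC[C@@](C)(O)[C@H]1Cc1c(O)c(C)c(O)c(C(=O)C(C)C)c1O | intermediate
15 | 3-methylbut-2-en-1-ol | CC(C)=CCO | starting material
16 | methyl chloroformate | COC(Cl)=O | starting material
17 | methyl 3-methylbut-2-en-1-yl carbonate | COC(=O)OCC=C(C)C | intermediate
18 | (6R)-3,5-dihydroxy-4-{[(1S,2R,5R)-2-hydroxy-2-methyl-5-(prop-1-en-2-yl)cyclopentyl]methyl}-6-methyl-6-(3-methylbut-2-en-1-yl)-2-(2-methylpropanoyl)cyclohexa-2,4-dien-1-one | C=C(C)[C@@H]1CC[C@@](C)(O)[C@H]1CC1=C(O)[C@@](C)(CC=C(C)C)C(=O)C(C(=O)C(C)C)=C1O | target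

**Step count and risks**

Total step count: 9. Longest linear sequence: 8 (steps 1–7 and 9; step 8 is a one-step side branch).

Steps most likely to fail:

Step 5. The catalytic asymmetric conjugate addition may be sluggish or poorly face-selective, because the enone carries a very bulky α-substituent and an alkenyl Grignard reagent is a demanding nucleophile for this catalyst class. Fallback: from 10 a racemic copper-catalysed addition (CH2=C(CH3)MgBr, CuBr·SMe2 10 mol %, TMSCl, THF, –78 °C; aq HCl; DBU) should give 12 together with its mirror image, the (2R,3S)-ketone F1. The pair is taken through steps 6 and 7 unchanged, giving 13 with the (1S,2R,3S)-alcohol F2 and 14 with the enantiomeric triol F3. In step 9 the ligand-controlled prenylation then turns the enantiomeric pair into two diastereomers, 18 and the (6R)-dienone carrying the mirror-image cyclopentyl unit F4, which differ in physical properties and are separated by chromatography. The sequence rejoins the route at 18, at the cost of half the material.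

Step 9. Facial selectivity at the methyl-bearing ring carbon may be poor, or alkylation may compete at the ring carbon carrying the cyclopentylmethyl arm. Fallback: from 14 a classical base-mediated C-prenylation (prenyl bromide 1.05 equiv, aq KOH or NaOMe/MeOH, 0 °C) without any chiral catalyst should give 18 together with its epimer at the ring quaternary carbon, the (6S)-dienone F5. The two epimers are separated by preparative HPLC, rejoining the route at 18.

Step 4. Ethylene uptake by the hindered cluster may be slow, so that decomplexation of the alkyne outruns cycloaddition. Fallback: from 8 vinyl benzoate serves as a liquid ethylene surrogate with a removable activating group (N-methylmorpholine N-oxide, CH2Cl2, rt → 40 °C), giving the racemic 5-benzoyloxy enone F6. Its α-acyloxy ketone is then cleaved reductively (SmI2, THF/MeOH, –78 °C) to rejoin the route at 10.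

**Further compounds**

F1 | step 5 | (2R,3S)-2-{[2,4,6-tris(tert-butyldimethylsilyloxy)-3-methyl-5-(2-methylpropanoyl)phenyl]methyl}-3-(prop-1-en-2-yl)cyclopentan-1-one | C=C(C)[C@H]1CCC(=O)[C@@H]1Cc1c(O[Si](C)(C)C(C)(C)C)c(C)c(O[Si](C)(C)C(C)(C)C)c(C(=O)C(C)C)c1O[Si](C)(C)C(C)(C)C
F2 | step 5 | (1S,2R,3S)-1-methyl-2-{[2,4,6-tris(tert-butyldimethylsilyloxy)-3-methyl-5-(2-methylpropanoyl)phenyl]methyl}-3-(prop-1-en-2-yl)cyclopentan-1-ol | C=C(C)[C@H]1CC[C@](C)(O)[C@@H]1Cc1c(O[Si](C)(C)C(C)(C)C)c(C)c(O[Si](C)(C)C(C)(C)C)c(C(=O)C(C)C)c1O[Si](C)(C)C(C)(C)C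
F3 | step 5 | 1-[2,4,6-trihydroxy-3-{[(1R,2S,5S)-2-hydroxy-2-methyl-5-(prop-1-en-2-yl)cyclopentyl]methyl}-5-methylphenyl]-2-methylpropan-1-one | C=C(C)[C@H]1CC[C@](C)(O)[C@@H]1Cc1c(O)c(C)c(O)c(C(=O)C(C)C)c1O
F4 | step 5 | (6R)-3,5-dihydroxy-4-{[(1R,2S,5S)-2-hydroxy-2-methyl-5-(prop-1-en-2-yl)cyclopentyl]methyl}-6-methyl-6-(3-methylbut-2-en-1-yl)-2-(2-methylpropanoyl)cyclohexa-2,4-dien-1-one | C=C(C)[C@H]1CC[C@](C)(O)[C@@H]1CC1=C(O)[C@@](C)(CC=C(C)C)C(=O)C(C(=O)C(C)C)=C1O
F5 | step 9 | (6S)-3,5-dihydroxy-4-{[(1S,2R,5R)-2-hydroxy-2-methyl-5-(prop-1-en-2-yl)cyclopentyl]methyl}-6-methyl-6-(3-methylbut-2-en-1-yl)-2-(2-methylpropanoyl)cyclohexa-2,4-dien-1-one | C=C(C)[C@@H]1CC[C@@](C)(O)[C@H]1CC1=C(O)[C@](C)(CC=C(C)C)C(=O)C(C(=O)C(C)C)=C1O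
F6 | step 4 | 3-{[2,4,6-tris(tert-butyldimethylsilyloxy)-3-methyl-5-(2-methylpropanoyl)phenyl]methyl}-2-oxocyclopent-3-en-1-yl benzoate (racemic) | CC(C)C(=O)c1c(O[Si](C)(C)C(C)(C)C)c(C)c(O[Si](C)(C)C(C)(C)C)c(CC2=CCC(OC(=O)c3ccccc3)C2=O)c1O[Si](C)(C)C(C)(C)C
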